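## The problem

The target joins two 5,7-dimethoxycoumarin units to a 1,4-dimethylcyclohex-3-ene. Coumarin B is bonded through its C8 directly to ring carbon C6, and coumarin A through its C8 and an E-vinylene to the quaternary carbon C1. There are only two stereocentres, C1 (methyl, vinylene, two ring carbons) and the adjacent C6 (tertiary, allylic and benzylic), with vinylene and aryl cis; both are R. As ring neighbours one can control the other, so a single absolute element is enough, and nothing else in the molecule can relay chirality. The hardest bond is C6–C8 of coumarin B: it lies next to the quaternary carbon and ends on an aryl carbon flanked by two oxygen substituents, so any aryl–C(sp3) coupling or conjugate arylation there is doubly hindered. Sensitive groups are the two lactones (opened by hydroxide or alkoxide, attacked by organolithiums and hydrides), the trisubstituted C4=C5 alkene (protonated by acid and then captured by a free ortho-phenol) and the doubly activated C6–H. The enabling feature is the oxygen pattern of the benzene ring of coumarin B: O1 on C8a, the methoxy on C7 and the methoxy on C5 are mutually meta, and C8 sits between two of them. A vinylketene and an ynol ether assemble exactly such a ring, so it can be grown on C6 from an alkyne instead of being attached to it.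

## Retrosynthesis

Target 38 is cut at the bond between the vinylene carbon and C8 of coumarin A, giving alkenylboronate 37 and iodocoumarin 36 (one step from 35). Compared with an olefination from a C1 aldehyde, this keeps base-sensitive coumarin ylides out of the route and takes the E geometry from syn-hydroboration of the terminal alkyne 34. The forward coupling must tolerate a di-ortho-substituted iodide and two lactones.

Alkyne 34 is traced back to phenol 27 by opening the pyranone of coumarin B at O1–C2 and at the C3=C4 alkene: lactone 32 comes from salicylaldehyde 29 and ylide 30, and 29 from ortho-formylation of 27. Exchange of silicon for methyl at O7 and loss of the alkyne silyl group (33, then 34) complete this stage. The two oxygens flanking C8 must be differentiated, one free and one masked; either sense leads to the same coumarin.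

Phenol 27 is cut at three ring bonds, C8–C8a, C6–C7 and C4a–C8a, to siloxyalkyne 20 and cyclobutenone 22 (one step from 21). Against attaching a preformed trioxygenated arene to C6, this makes the crowded C6–C8 bond an ordinary alkyne–ring bond that exists long before the arene does, and it delivers the oxygens already differentiated. The forward reaction needs a thermal pericyclic cascade of defined regiochemistry that ignores the second alkyne on C1.

Siloxyalkyne 20 comes from terminal alkyne 17 by oxidation of its acetylide and O-silylation, and 17 from bis-silyl diyne 16 by selective loss of the trimethylsilyl group. This fixes the order of events: the C6 alkyne must arrive early with the labile silyl group and the C1 alkyne late with the robust one. No step in between may use alkoxide or fluoride.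

Diyne 16 is cut at the C1 alkyne to aldehyde 13 by way of dibromoalkene 14. A dibromo-olefination and elimination with in-flask silylation is chosen over carbonate-mediated homologations, which would strip the C6 silyl group.

Aldehyde 13 is traced to thioester 12 and this, by removal of the C1 methyl group, to thioester 10. The C1–CH3 bond is made by enolate alkylation under control of C6. The thioester is chosen because a thiolate frees it from the auxiliary without touching the C–Si bond, it enolises cleanly, and it is reduced to the aldehyde in one operation.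

Thioester 10 comes from imide 9, and 9 is cut at C1–C6 and C2–C3 to diene 4 and acrylimide 8. The Diels–Alder reaction forms the ring, places methyl and alkynyl correctly through their cooperating directing effects, and sets C6 absolutely through the auxiliary. Routes that would add the C6 alkyne by conjugate addition next to a preformed quaternary centre were set aside, because a methyl and an alkynyl group differ too little in size to steer an incoming nucleophile or to be told apart in a desymmetrisation.

Diene 4 is made from aldehyde 1 and ylide 2 by way of enone 3 (two olefinations), and acrylimide 8 from oxazolidinone 5 and acid chloride 6.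

## Roads not taken

Alternative 1: The cut is at the C6–aryl bond and the C1–CH3 bond. Forward, a rhodium complex of a chiral diene ligand would add arylzinc reagent A3 to C6 of dienoate A2, and the ester enolate would be methylated in the same flask to give A1, aryl cis to ester. Its merits are two bonds and both stereocentres in one catalytic operation from an achiral ring, with the benzene ring of coumarin B arriving ready-made. Up to the stage of the C6 arene it is clearly shorter than the chosen plan. Its weak points:
- The nucleophile carries two ortho oxygens and must reach a β-carbon of a cyclic dienoate, where 1,6-addition at C4 competes.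
- Enantioselectivity would rest on ortho,ortho-disubstituted aryl donors, which transfer slowly.
- The methoxymethyl ether must later be removed with acid beside the C4=C5 alkene, where a free ortho-phenol can add across it.

The methylation uses the same C6-to-C1 relay as step 6 here, so there is no gain in that respect. Against its brevity the chosen plan sets a C6–C bond made by cycloaddition, an arene whose oxygens emerge differentiated without an acid deprotection, and absolute control from a recoverable auxiliary.

Alternative 2: The cut is C5–C6. Forward, acid would ionise benzylic alcohol A5 at C6 (either carbinol epimer), and the Z-vinylsilane would attack the cation through its silicon-bearing carbon to close the cyclohexene as A4, with the alkene fixed at C4=C5 by loss of silicon. Its merits are that coumarin B is carried in complete, the closure is stereoconvergent at the carbinol carbon, and the alkene position is not in doubt. After A4 only desilylation, hydroboration and coupling remain, fewer steps than the chosen plan needs after its key step. Its weak points: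
- C6 must be steered by the open-chain quaternary carbon C1, whose methyl and silylethynyl groups differ little in a chair-like transition state, so the cis/trans outcome is hard to predict.
- The cation sits next to a quaternary propargylic carbon and can suffer 1,2-shifts.
- The quaternary stereocentre must first be made enantiopure in an acyclic setting.

The chosen plan is longer, but fixes the relative configuration by a suprafacial cycloaddition and an anti alkylation on a ring, both with clear models.

Alternative 3: The cut is C1–C6. Forward, the silyl ketene acetal of δ-lactone A7 would undergo an Ireland–Claisen [3,3] shift through the boat transition state that the ring enforces. C1–C6 forms, the lactone C–O bond at C4 breaks, the alkene moves to C4=C5, and acid A6 results with aryl cis to carboxyl. Its merits are that the hindered bond between the two stereocentres is made intramolecularly with chirality transfer from one carbinol centre, and the arene is in place early. In making the C1–C6 bond it is at least as good as the Diels–Alder reaction used here, and it creates the quaternary centre in the same step, which the chosen plan does not. Its weak points: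
- A7 needs an enantiopure tertiary allylic carbinol, itself a fully substituted stereocentre.
- That C–O bond is tertiary, allylic and conjugated to an electron-rich styrene, so ionisation and elimination threaten during enolisation and silylation.
- As in alternative 1, an acid-labile ether must be cleaved next to the ring alkene before the pyranone can be built.

The chosen plan sets against this a cheaper source of chirality, no ionisable tertiary ester, and no acid step once the phenol is free.

Key step: step 13

Remark: cyclohexene locants follow the target in every name (C1 quaternary carbon, C4=C5 alkene with methyl on C4, C6 the carbon that ends on coumarin B). CIP descriptors change along the route only where substituent priorities change; the spatial arrangement at C1 and C6 is constant from 12 onward.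

Assumption: iodination of 35 is taken to occur at C8 (ortho to one methoxy group, para to the other, less crowded than C6), and 22 is made in one step because its commercial supply is uncertain.

## Steps

Step 1
Reactants: 1 3-(trimethylsilyl)prop-2-ynal; 2 1-(triphenyl-λ5-phosphanylidene)propan-2-one
Product: 3 (E)-6-(trimethylsilyl)hex-3-en-5-yn-2-one
Conditions: CH2Cl2, 0 °C → rt
Reagents that add atoms: none
Why: Wittig olefination with a stabilised ylide, which should give the E-enone; nothing in the medium can cleave the C–Si bond.

Step 2
Reactants: 3 (E)-6-(trimethylsilyl)hex-3-en-5-yn-2-one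
Product: 4 (E)-trimethyl(5-methylhexa-3,5-dien-1-yn-1-yl)silane
Conditions: Ph3PCH3Br, NaN(SiMe3)2, THF, 0 °C; then 3, 0 °C → rt
Reagents that add atoms: methyltriphenylphosphonium bromide, C[P+](c1ccccc1)(c1ccccc1)c1ccccc1.[Br-]
Why: Wittig methylenation; the unstabilised ylide adds 1,2 to the enone carbonyl and leaves the E-alkene alone. An amide base is used so that no alkoxide meets the trimethylsilyl alkyne.

Step 3
Reactants: 5 (R)-4-benzyl-1,3-oxazolidin-2-one; 6 acryloyl chloride
Product: 8 (R)-3-acryloyl-4-benzyl-1,3-oxazolidin-2-one, via bromomagnesium salt 7 (not isolated)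
Conditions: MeMgBr (1.0 equiv), THF, 0 °C; then 6, −78 → 0 °C
Reagents that add atoms: none
Why: N-acylation of an oxazolidinone; the bromomagnesium salt is chosen because it is less prone than the lithium salt to start anionic polymerisation of the acrylimide.

Step 4
Reactants: 4 (E)-trimethyl(5-methylhexa-3,5-dien-1-yn-1-yl)silane; 8 (R)-3-acryloyl-4-benzyl-1,3-oxazolidin-2-one
Product: 9 (R)-4-benzyl-3-{(1S,6R)-4-methyl-6-[(trimethylsilyl)ethynyl]cyclohex-3-ene-1-carbonyl}-1,3-oxazolidin-2-one (acyl and alkynyl cis)
Conditions: Et2AlCl (1.4 equiv), CH2Cl2, −78 → −40 °C; aq. HCl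
Reagents that add atoms: none
Why: Auxiliary-controlled Diels–Alder reaction of an N-acryloyl oxazolidinone: Et2AlCl gives the chelated s-cis acrylimide, the benzyl group screens the Si face of C-α, and the diene adds endo to the Re face. The C4 methyl and the C6 alkynyl group both make the CH2 terminus of the diene the nucleophilic end, which bonds to C-β and places the alkynyl carbon next to the acyl carbon. C6 is thereby set (alkynyl cis to acyl) and 9 is purified as one diastereomer; the configuration at C1 is provisional.

Step 5
Reactants: 9 Diels–Alder imide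
Product: 10 S-ethyl (1S,6R)-4-methyl-6-[(trimethylsilyl)ethynyl]cyclohex-3-ene-1-carbothioate
Conditions: EtSH, n-BuLi, THF, 0 °C; aq. NH4Cl
Reagents that add atoms: ethanethiol, CCS
Why: Transthioesterification of an N-acyloxazolidinone by lithium ethanethiolate at the exocyclic carbonyl; the soft thiolate does not attack silicon, and the auxiliary is recovered. Any epimerisation at C1 is harmless because C1 becomes trigonal in the next step.

Step 6
Reactants: 10 S-ethyl thioester (C1–H)
Product: 12 S-ethyl (1S,6S)-1,4-dimethyl-6-[(trimethylsilyl)ethynyl]cyclohex-3-ene-1-carbothioate, via lithium enolate 11 (not isolated)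
Conditions: LiN(i-Pr)2, THF, −78 °C; then MeI, DMPU, −78 → −40 °C
Reagents that add atoms: iodomethane, CI
Why: C-Alkylation of a thioester lithium enolate with C6 as the controlling element: allylic 1,3-strain against the exocyclic enolate pushes the C6 alkynyl group pseudoaxial, and iodomethane should enter C1 from the opposite face. The methyl group then lies trans to the alkynyl group and the thioester carbon cis to it, the relation the target needs between vinylene and aryl.

Step 7
Reactants: 12 methylated thioester
Product: 13 (1S,6R)-1,4-dimethyl-6-[(trimethylsilyl)ethynyl]cyclohex-3-ene-1-carbaldehyde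
Conditions: i-Bu2AlH, CH2Cl2, −78 °C; aq. potassium sodium tartrate
Reagents that add atoms: none
Why: Partial reduction of a thioester by i-Bu2AlH at low temperature stops at the aldehyde oxidation level. The aldehyde has no α-hydrogen, so C1 cannot epimerise, and the silylalkyne is inert at −78 °C.

Step 8
Reactants: 13 aldehyde
Product: 14 (1S,6R)-1-(2,2-dibromoethenyl)-1,4-dimethyl-6-[(trimethylsilyl)ethynyl]cyclohex-3-ene
Conditions: CBr4, PPh3, CH2Cl2, 0 °C
Reagents that add atoms: carbon tetrabromide, BrC(Br)(Br)Br
Why: First stage of the Corey–Fuchs homologation on a non-enolisable aldehyde; the neutral conditions keep the trimethylsilyl alkyne, which a carbonate/methanol homologation would not.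

Step 9
Reactants: 14 dibromoalkene
Product: 16 (1S,6R)-1,4-dimethyl-1-[(triisopropylsilyl)ethynyl]-6-[(trimethylsilyl)ethynyl]cyclohex-3-ene, via lithium acetylide 15 (not isolated)
Conditions: n-BuLi (2.2 equiv), THF, −78 → 0 °C; then i-Pr3SiOTf, −78 °C → rt
Reagents that add atoms: triisopropylsilyl trifluoromethanesulfonate, CC(C)[Si](C(C)C)(C(C)C)OS(=O)(=O)C(F)(F)F
Why: Second stage of the Corey–Fuchs sequence: bromine–lithium exchange, loss of LiBr and 1,2-hydrogen shift give the alkyne, which is deprotonated to 15 and capped by the bulky silyl triflate. The C1 alkyne now carries the robust silyl group and the C6 alkyne the labile one.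

Step 10
Reactants: 16 bis-silyl diyne
Product: 17 (1S,6S)-6-ethynyl-1,4-dimethyl-1-[(triisopropylsilyl)ethynyl]cyclohex-3-ene
Conditions: K2CO3, MeOH/THF, rt
Reagents that add atoms: none
Why: Carbonate-catalysed methanolysis of the C–Si bond is fast for trimethylsilyl and negligible for triisopropylsilyl alkynes, so only the C6 alkyne should be unmasked.

Step 11
Reactants: 17 terminal alkyne
Product: 20 (1S,6R)-1,4-dimethyl-1-[(triisopropylsilyl)ethynyl]-6-[(triisopropylsilyloxy)ethynyl]cyclohex-3-ene, via lithium acetylide 18 (not isolated), via lithium ynolate 19 (not isolated)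
Conditions: n-BuLi, THF, −78 °C; t-BuOOLi (from t-BuOOH and LiN(SiMe3)2), −78 → 0 °C; i-Pr3SiOTf, −78 → 0 °C
Reagents that add atoms: tert-butyl hydroperoxide, CC(C)(C)OO; triisopropylsilyl trifluoromethanesulfonate, CC(C)[Si](C(C)C)(C(C)C)OS(=O)(=O)C(F)(F)F
Why: Established route from terminal alkynes to triisopropylsiloxyalkynes: acetylide 18 attacks the peroxide oxygen to give ynolate 19, and the bulky silyl triflate reacts at oxygen, not carbon. C6–H is far less acidic than the alkyne C–H, so C6 should keep its configuration.

Step 12
Reactants: 21 cyclobutane-1,3-dione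
Product: 22 3-methoxycyclobut-2-en-1-one
Conditions: Me3SiCHN2, MeOH/PhMe, 0 °C → rt
Reagents that add atoms: (trimethylsilyl)diazomethane, C[Si](C)(C)C=[N+]=[N-]
Why: O-Methylation of a vinylogous acid (the dione exists as its enol) by a diazoalkane; methanol releases the methylating species from the silyl reagent.

Step 13
Reactants: 20 siloxyalkyne; 22 3-methoxycyclobut-2-en-1-one
Product: 27 2-{(1S,6R)-1,4-dimethyl-1-[(triisopropylsilyl)ethynyl]cyclohex-3-en-6-yl}-5-methoxy-3-(triisopropylsilyloxy)phenol, via vinylketene 23 (not isolated), via vinylcyclobutenone 24 (not isolated), via dienylketene 25 (not isolated), via cyclohexadienone 26 (not isolated)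
Conditions: 22 (1.5 equiv), PhMe, 80 → 110 °C, sealed tube
Reagents that add atoms: none
Why: Danheiser benzannulation of a cyclobutenone with a siloxyalkyne, a known cascade of four pericyclic events. Heat opens 22 by 4π electrocyclic ring opening to methoxy vinylketene 23, whose electrophilic central carbon is attacked by the alkyne carbon remote from oxygen (the one bearing the cyclohexenyl group), so the [2+2] adduct 24 has the ring substituent next to the carbonyl and the siloxy group next to the former ketene CH. A second 4π opening gives dienylketene 25, thermal disrotatory 6π electrocyclisation closes the six-membered ring as dienone 26, and tautomerisation gives phenol 27. The new bonds are C8–C8a and C6–C7 (from the [2+2] step) and C4a–C8a (from the 6π closure); the only ring that remains is the benzene ring of coumarin B. No stereocentre is created, and C1 and C6 are not at risk because no acid, base or metal is present. The selectivity needed is regiochemical and chemoselective: ketene/ynol ether polarisation puts the cyclohexenyl carbon between hydroxyl and siloxy with methoxy para, and the electron-rich siloxyalkyne should react far faster than the hindered silylalkyne or the ring alkene. The two flanking oxygens emerge differentiated, which the lactone closure needs, and either sense would lead to the same coumarin.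

Step 14
Reactants: 27 phenol
Product: 29 2-hydroxy-6-methoxy-3-{(1S,6R)-1,4-dimethyl-1-[(triisopropylsilyl)ethynyl]cyclohex-3-en-6-yl}-4-(triisopropylsilyloxy)benzaldehyde, via salicyl alcohol 28 (not isolated)
Conditions: MgCl2, Et3N, (CH2O)n, MeCN, reflux; cold dilute HCl
Reagents that add atoms: formaldehyde (as paraformaldehyde), C=O
Why: Casnati–Skattebøl ortho-formylation: the magnesium phenoxide delivers formaldehyde to the only free ortho position to give 28, which a second formaldehyde oxidises by hydride transfer. The activated position para to the hydroxyl is not reached by this chelation-bound electrophile, and the silyl groups tolerate Et3N.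

Step 15
Reactants: 29 salicylaldehyde; 30 ethyl 2-(triphenyl-λ5-phosphanylidene)acetate
Product: 32 8-{(1S,6R)-1,4-dimethyl-1-[(triisopropylsilyl)ethynyl]cyclohex-3-en-6-yl}-5-methoxy-7-(triisopropylsilyloxy)-2H-chromen-2-one, via E-cinnamate 31 (not isolated)
Conditions: PhNEt2, reflux (ca. 215 °C)
Reagents that add atoms: none
Why: Wittig olefination gives 31; in refluxing diethylaniline the alkene isomerises and the phenol closes the lactone with loss of ethanol, the classical one-flask coumarin synthesis from salicylaldehydes. The silyl ether is meta to the reacting oxygen and cannot migrate to it, and the stereocentres have no thermal pathway in this weakly basic medium.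

Step 16
Reactants: 32 silylated coumarin
Product: 33 8-[(1S,6R)-1-ethynyl-1,4-dimethylcyclohex-3-en-6-yl]-7-hydroxy-5-methoxy-2H-chromen-2-one
Conditions: n-Bu4NF, THF, 0 °C → rt; aq. NH4Cl
Reagents that add atoms: none
Why: Fluoride cleaves the aryl O–Si bond at once and the alkynyl C–Si bond on warming, so one operation frees both the 7-hydroxyl and the terminal alkyne. Buffered work-up avoids acid, which could add the phenol across C4=C5.

Step 17
Reactants: 33 7-hydroxycoumarin
Product: 34 8-[(1S,6R)-1-ethynyl-1,4-dimethylcyclohex-3-en-6-yl]-5,7-dimethoxy-2H-chromen-2-one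
Conditions: MeI, K2CO3, acetone, 50 °C
Reagents that add atoms: iodomethane, CI
Why: Williamson methylation of the acidic 7-hydroxycoumarin; carbonate does not deprotonate the terminal alkyne, and the lactone is stable to it in acetone.

Step 18
Reactants: 35 5,7-dimethoxy-2H-chromen-2-one
Product: 36 8-iodo-5,7-dimethoxy-2H-chromen-2-one
Conditions: N-iodosuccinimide, CF3CO2H (cat.), MeCN, rt
Reagents that add atoms: N-iodosuccinimide, O=C1CCC(=O)N1I
Why: Electrophilic aromatic iodination; C8 is ortho to the 7-methoxy and para to the 5-methoxy group and less crowded than C6, which lies between both methoxy groups.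

Step 19
Reactants: 34 terminal alkyne
Product: 37 8-{(1R,6R)-1,4-dimethyl-1-[(E)-2-(4,4,5,5-tetramethyl-1,3,2-dioxaborolan-2-yl)ethenyl]cyclohex-3-en-6-yl}-5,7-dimethoxy-2H-chromen-2-one
Conditions: pinacolborane, (c-C6H11)2BH (10 mol %), THF, rt
Reagents that add atoms: pinacolborane, CC1(C)OBOC1(C)C
Why: Borane-catalysed syn-hydroboration of a terminal alkyne with pinacolborane; boron goes to the unhindered terminal carbon and gives the E-alkenylboronate. The hindered dialkylborane carrier should not touch the trisubstituted alkene, the coumarin C3=C4 bond or the lactone at room temperature.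

Step 20
Reactants: 37 alkenylboronate; 36 8-iodo-5,7-dimethoxy-2H-chromen-2-one
Product: 38 8-{(1R,6R)-1-[(E)-2-(5,7-dimethoxy-2-oxo-2H-chromen-8-yl)ethenyl]-1,4-dimethylcyclohex-3-en-6-yl}-5,7-dimethoxy-2H-chromen-2-one (CNP0164660.2)
Conditions: Pd(OAc)2, 2-dicyclohexylphosphino-2′,6′-dimethoxybiphenyl, K3PO4, THF/H2O, 60 °C
Reagents that add atoms: none
Why: Suzuki–Miyaura coupling with retention of the E geometry; the electron-rich biarylphosphine promotes oxidative addition and transmetalation at the di-ortho-substituted iodide. Aqueous phosphate is mild enough for both lactones and leaves C6–H alone, so neither stereocentre is at risk.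

## Compound list

1 | 3-(trimethylsilyl)prop-2-ynal | C[Si](C)(C)C#CC=O | starting material
2 | 1-(triphenyl-λ5-phosphanylidene)propan-2-one | CC(=O)C=P(c1ccccc1)(c1ccccc1)c1ccccc1 | starting material
3 | (E)-6-(trimethylsilyl)hex-3-en-5-yn-2-one | CC(=O)/C=C/C#C[Si](C)(C)C | intermediate
4 | (E)-trimethyl(5-methylhexa-3,5-dien-1-yn-1-yl)silane | C=C(C)/C=C/C#C[Si](C)(C)C | intermediate
5 | (R)-4-benzyl-1,3-oxazolidin-2-one | O=C1N[C@H](Cc2ccccc2)CO1 | starting material
6 | acryloyl chloride | C=CC(Cl)=O | starting material
7 | bromomagnesium salt of 5 (N-metalated) | O=C1N([Mg]Br)[C@H](Cc2ccccc2)CO1 | intermediate (not isolated)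
8 | (R)-3-acryloyl-4-benzyl-1,3-oxazolidin-2-one | C=CC(=O)N1[C@H](Cc2ccccc2)COC1=O | intermediate
9 | (R)-4-benzyl-3-{(1S,6R)-4-methyl-6-[(trimethylsilyl)ethynyl]cyclohex-3-ene-1-carbonyl}-1,3-oxazolidin-2-one (acyl and alkynyl cis) | O=C(N1[C@H](Cc2ccccc2)COC1=O)[C@H]1CCC(C)=C[C@H]1C#C[Si](C)(C)C | intermediate
10 | S-ethyl (1S,6R)-4-methyl-6-[(trimethylsilyl)ethynyl]cyclohex-3-ene-1-carbothioate | CCSC(=O)[C@H]1CCC(C)=C[C@H]1C#C[Si](C)(C)C | intermediate
11 | lithium enolate of 10 (C1 trigonal; 6S) | CCSC(O[Li])=C1CCC(C)=C[C@H]1C#C[Si](C)(C)C | intermediate (not isolated)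
12 | S-ethyl (1S,6S)-1,4-dimethyl-6-[(trimethylsilyl)ethynyl]cyclohex-3-ene-1-carbothioate (thioester cis to alkynyl) | CCSC(=O)[C@@]1(C)CCC(C)=C[C@H]1C#C[Si](C)(C)C | intermediate
13 | (1S,6R)-1,4-dimethyl-6-[(trimethylsilyl)ethynyl]cyclohex-3-ene-1-carbaldehyde | O=C[C@@]1(C)CCC(C)=C[C@H]1C#C[Si](C)(C)C | intermediate
14 | (1S,6R)-1-(2,2-dibromoethenyl)-1,4-dimethyl-6-[(trimethylsilyl)ethynyl]cyclohex-3-ene | BrC(Br)=C[C@@]1(C)CCC(C)=C[C@H]1C#C[Si](C)(C)C | intermediate
15 | {(1S,6R)-1,4-dimethyl-6-[(trimethylsilyl)ethynyl]cyclohex-3-en-1-yl}ethynyllithium | [Li]C#C[C@@]1(C)CCC(C)=C[C@H]1C#C[Si](C)(C)C | intermediate (not isolated)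
16 | (1S,6R)-1,4-dimethyl-1-[(triisopropylsilyl)ethynyl]-6-[(trimethylsilyl)ethynyl]cyclohex-3-ene | CC(C)[Si](C(C)C)(C(C)C)C#C[C@@]1(C)CCC(C)=C[C@H]1C#C[Si](C)(C)C | intermediate
17 | (1S,6S)-6-ethynyl-1,4-dimethyl-1-[(triisopropylsilyl)ethynyl]cyclohex-3-ene | CC(C)[Si](C(C)C)(C(C)C)C#C[C@@]1(C)CCC(C)=C[C@H]1C#C | intermediate
18 | lithium acetylide of 17 (1S,6S; lithium on the C6 alkyne) | CC(C)[Si](C(C)C)(C(C)C)C#C[C@@]1(C)CCC(C)=C[C@H]1C#C[Li] | intermediate (not isolated)
19 | lithium 2-{(1S,6R)-1,4-dimethyl-1-[(triisopropylsilyl)ethynyl]cyclohex-3-en-6-yl}ethynolate | CC(C)[Si](C(C)C)(C(C)C)C#C[C@@]1(C)CCC(C)=C[C@H]1C#CO[Li] | intermediate (not isolated)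
20 | (1S,6R)-1,4-dimethyl-1-[(triisopropylsilyl)ethynyl]-6-[(triisopropylsilyloxy)ethynyl]cyclohex-3-ene | CC(C)[Si](C(C)C)(C(C)C)C#C[C@@]1(C)CCC(C)=C[C@H]1C#CO[Si](C(C)C)(C(C)C)C(C)C | intermediate
21 | cyclobutane-1,3-dione | O=C1CC(=O)C1 | starting material
22 | 3-methoxycyclobut-2-en-1-one | COC1=CC(=O)C1 | intermediate
23 | 3-methoxybuta-1,3-dien-1-one (methoxy vinylketene) | C=C(OC)C=C=O | intermediate (not isolated)
24 | 2-{(1S,6R)-1,4-dimethyl-1-[(triisopropylsilyl)ethynyl]cyclohex-3-en-6-yl}-4-(1-methoxyethenyl)-3-(triisopropylsilyloxy)cyclobut-2-en-1-one (C4 of the four-membered ring either configuration) | CC(C)[Si](C(C)C)(C(C)C)C#C[C@@]1(C)CCC(C)=C[C@H]1C1=C(O[Si](C(C)C)(C(C)C)C(C)C)C(C(OC)=C)C1=O | intermediate (not isolated)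
25 | 2-{(1S,6R)-1,4-dimethyl-1-[(triisopropylsilyl)ethynyl]cyclohex-3-en-6-yl}-5-methoxy-3-(triisopropylsilyloxy)hexa-1,3,5-trien-1-one (C2 and C5 cis across C3=C4) | CC(C)[Si](C(C)C)(C(C)C)C#C[C@@]1(C)CCC(C)=C[C@H]1C(=C=O)/C(O[Si](C(C)C)(C(C)C)C(C)C)=C\C(OC)=C | intermediate (not isolated)
26 | 2-{(1S,6R)-1,4-dimethyl-1-[(triisopropylsilyl)ethynyl]cyclohex-3-en-6-yl}-5-methoxy-3-(triisopropylsilyloxy)cyclohexa-2,4-dien-1-one | CC(C)[Si](C(C)C)(C(C)C)C#C[C@@]1(C)CCC(C)=C[C@H]1C1=C(O[Si](C(C)C)(C(C)C)C(C)C)C=C(OC)CC1=O | intermediate (not isolated)
27 | 2-{(1S,6R)-1,4-dimethyl-1-[(triisopropylsilyl)ethynyl]cyclohex-3-en-6-yl}-5-methoxy-3-(triisopropylsilyloxy)phenol | CC(C)[Si](C(C)C)(C(C)C)C#C[C@@]1(C)CCC(C)=C[C@H]1c1c(O)cc(OC)cc1O[Si](C(C)C)(C(C)C)C(C)C | intermediate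
28 | 2-(hydroxymethyl)-3-methoxy-6-{(1S,6R)-1,4-dimethyl-1-[(triisopropylsilyl)ethynyl]cyclohex-3-en-6-yl}-5-(triisopropylsilyloxy)phenol | CC(C)[Si](C(C)C)(C(C)C)C#C[C@@]1(C)CCC(C)=C[C@H]1c1c(O)c(CO)c(OC)cc1O[Si](C(C)C)(C(C)C)C(C)C | intermediate (not isolated)
29 | 2-hydroxy-6-methoxy-3-{(1S,6R)-1,4-dimethyl-1-[(triisopropylsilyl)ethynyl]cyclohex-3-en-6-yl}-4-(triisopropylsilyloxy)benzaldehyde | CC(C)[Si](C(C)C)(C(C)C)C#C[C@@]1(C)CCC(C)=C[C@H]1c1c(O)c(C=O)c(OC)cc1O[Si](C(C)C)(C(C)C)C(C)C | intermediate
30 | ethyl 2-(triphenyl-λ5-phosphanylidene)acetate | CCOC(=O)C=P(c1ccccc1)(c1ccccc1)c1ccccc1 | starting material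
31 | ethyl (E)-3-[2-hydroxy-6-methoxy-3-{(1S,6R)-1,4-dimethyl-1-[(triisopropylsilyl)ethynyl]cyclohex-3-en-6-yl}-4-(triisopropylsilyloxy)phenyl]prop-2-enoate | CC(C)[Si](C(C)C)(C(C)C)C#C[C@@]1(C)CCC(C)=C[C@H]1c1c(O)c(/C=C/C(=O)OCC)c(OC)cc1O[Si](C(C)C)(C(C)C)C(C)C | intermediate (not isolated)
32 | 8-{(1S,6R)-1,4-dimethyl-1-[(triisopropylsilyl)ethynyl]cyclohex-3-en-6-yl}-5-methoxy-7-(triisopropylsilyloxy)-2H-chromen-2-one | CC(C)[Si](C(C)C)(C(C)C)C#C[C@@]1(C)CCC(C)=C[C@H]1c1c(O[Si](C(C)C)(C(C)C)C(C)C)cc(OC)c2ccc(=O)oc12 | intermediate
33 | 8-[(1S,6R)-1-ethynyl-1,4-dimethylcyclohex-3-en-6-yl]-7-hydroxy-5-methoxy-2H-chromen-2-one | C#C[C@@]1(C)CCC(C)=C[C@H]1c1c(O)cc(OC)c2ccc(=O)oc12 | intermediate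
34 | 8-[(1S,6R)-1-ethynyl-1,4-dimethylcyclohex-3-en-6-yl]-5,7-dimethoxy-2H-chromen-2-one | C#C[C@@]1(C)CCC(C)=C[C@H]1c1c(OC)cc(OC)c2ccc(=O)oc12 | intermediate
35 | 5,7-dimethoxy-2H-chromen-2-one | COc1cc(OC)c2ccc(=O)oc2c1 | starting material
36 | 8-iodo-5,7-dimethoxy-2H-chromen-2-one | COc1cc(OC)c2ccc(=O)oc2c1I | intermediate
37 | 8-{(1R,6R)-1,4-dimethyl-1-[(E)-2-(4,4,5,5-tetramethyl-1,3,2-dioxaborolan-2-yl)ethenyl]cyclohex-3-en-6-yl}-5,7-dimethoxy-2H-chromen-2-one | CC1(C)OB(/C=C/[C@@]2(C)CCC(C)=C[C@H]2c2c(OC)cc(OC)c3ccc(=O)oc23)OC1(C)C | intermediate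
38 | 8-{(1R,6R)-1-[(E)-2-(5,7-dimethoxy-2-oxo-2H-chromen-8-yl)ethenyl]-1,4-dimethylcyclohex-3-en-6-yl}-5,7-dimethoxy-2H-chromen-2-one | COc1cc(OC)c2ccc(=O)oc2c1/C=C/[C@@]1(C)CCC(C)=C[C@H]1c1c(OC)cc(OC)c2ccc(=O)oc12 | target

## Step count and least certain steps

Total: 20 steps. Longest linear sequence: 17 steps (steps 1, 2, 4–11, 13–17, 19, 20).

Step 13 (key step). The cyclobutenone is a vinylogous ester and may open more slowly than the 3-alkyl cyclobutenones usually used. The siloxyalkyne, whose reacting carbon also carries a bulky secondary substituent, could then be lost to thermal degradation or adventitious hydrolysis before the ketene captures it. The fallback generates the same vinylketene without heat and sets out from 20. Purchased 3,3-dimethoxybutan-2-one loses methanol over an acid catalyst to give 3-methoxybut-3-en-2-one F1. Trifluoroacetylation (LiN(SiMe3)2, CF3CO2CH2CF3) gives 1,1,1-trifluoro-5-methoxyhex-5-ene-2,4-dione F2, and detrifluoroacetylative diazo transfer (MsN3, Et3N, H2O, MeCN) gives 1-diazo-3-methoxybut-3-en-2-one F3. Irradiating F3 with 20 at room temperature forms 23 by photochemical Wolff rearrangement; 24 follows at once, and brief warming carries it through 25 and 26 to 27, where the route is rejoined.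

Step 6. The alkynyl group on C6 is slim, so the facial bias it exerts on the enolate may be modest, with methylation partly on the wrong face. The fallback sets C1 in the cycloaddition instead and sets out from 4. A Diels–Alder reaction of 4 with purchased methacrolein is run under the N-protonated B-(o-tolyl)oxazaborolidine of α,α-diphenylprolinol as its bis(trifluoromethanesulfonyl)imide salt, with the catalyst antipode chosen so that the diene adds endo to the Re face of C-α. This gives aldehyde 13 directly, where the route is rejoined (F0: no new compound is made).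

Step 4. The strongly Lewis-acidic, stoichiometric promoter may oligomerise the enyne diene, or the endo preference may erode if this less nucleophilic diene needs a higher temperature. The fallback moves to catalyst control and sets out from 4. Cycloaddition with purchased 2,2,2-trifluoroethyl acrylate under the same class of oxazaborolidinium salt gives 2,2,2-trifluoroethyl (1S,6R)-4-methyl-6-[(trimethylsilyl)ethynyl]cyclohex-3-ene-1-carboxylate F4. Me2AlSEt (from AlMe3 and EtSH) converts F4 into thioester 10, where the route is rejoined.

Step 15. Thermal stress near 215 °C may cleave or scramble the aryl silyl ether, or the E-to-Z isomerisation that precedes lactonisation may stall on this crowded cinnamate. The fallback replaces thermal equilibration by a kinetically Z-selective olefination and sets out from 29. Horner–Wadsworth–Emmons reaction with ethyl (diphenoxyphosphoryl)acetate (NaH, THF, −78 °C → rt) gives the Z-cinnamate F5, which lactonises at room temperature to 32, where the route is rejoined.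

Step 20. Transmetalation to a palladium centre flanked by two ortho substituents may be slow, letting protodeboronation and base-induced lactone opening compete. The fallback avoids boron and aqueous base and sets out from 34. Hydrostannation (n-Bu3SnH, Pd(PPh3)2Cl2, THF) gives the E-alkenylstannane F6; the tert-alkyl group directs tin to the terminal carbon. Stille coupling with 36 (Pd(PPh3)4, CuI, CsF, DMF) gives 38.

## Further compounds

F1 | step 13 | 3-methoxybut-3-en-2-one | C=C(OC)C(C)=O
F2 | step 13 | 1,1,1-trifluoro-5-methoxyhex-5-ene-2,4-dione | C=C(OC)C(=O)CC(=O)C(F)(F)F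
F3 | step 13 | 1-diazo-3-methoxybut-3-en-2-one | C=C(OC)C(=O)C=[N+]=[N-]
F0 | step 6 | none | none
F4 | step 4 | 2,2,2-trifluoroethyl (1S,6R)-4-methyl-6-[(trimethylsilyl)ethynyl]cyclohex-3-ene-1-carboxylate | FC(F)(F)COC(=O)[C@H]1CCC(C)=C[C@H]1C#C[Si](C)(C)C
F5 | step 15 | ethyl (Z)-3-[2-hydroxy-6-methoxy-3-{(1S,6R)-1,4-dimethyl-1-[(triisopropylsilyl)ethynyl]cyclohex-3-en-6-yl}-4-(triisopropylsilyloxy)phenyl]prop-2-enoate | CC(C)[Si](C(C)C)(C(C)C)C#C[C@@]1(C)CCC(C)=C[C@H]1c1c(O)c(/C=C\C(=O)OCC)c(OC)cc1O[Si](C(C)C)(C(C)C)C(C)C
F6 | step 20 | 8-{(1S,6R)-1,4-dimethyl-1-[(E)-2-(tributylstannyl)ethenyl]cyclohex-3-en-6-yl}-5,7-dimethoxy-2H-chromen-2-one | CCCC[Sn](CCCC)(CCCC)/C=C/[C@@]1(C)CCC(C)=C[C@H]1c1c(OC)cc(OC)c2ccc(=O)oc12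
A1 | alternative 1 | methyl (1S,6S)-6-[2,4-dimethoxy-6-(methoxymethoxy)phenyl]-1,4-dimethylcyclohex-3-ene-1-carboxylate (aryl cis to ester) | COC(=O)[C@@]1(C)CCC(C)=C[C@H]1c1c(OCOC)cc(OC)cc1OC
A2 | alternative 1 | methyl 4-methylcyclohexa-1,3-diene-1-carboxylate | COC(=O)C1=CC=C(C)CC1
A3 | alternative 1 | [2,4-dimethoxy-6-(methoxymethoxy)phenyl]zinc chloride | COCOc1cc(OC)cc(OC)c1[Zn]Cl
A4 | alternative 2 | 8-{(1S,6R)-1,4-dimethyl-1-[(trimethylsilyl)ethynyl]cyclohex-3-en-6-yl}-5,7-dimethoxy-2H-chromen-2-one | C[Si](C)(C)C#C[C@@]1(C)CCC(C)=C[C@H]1c1c(OC)cc(OC)c2ccc(=O)oc12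
A5 | alternative 2 | 8-{(2R,5Z)-1-hydroxy-2,5-dimethyl-6-(trimethylsilyl)-2-[(trimethylsilyl)ethynyl]hex-5-en-1-yl}-5,7-dimethoxy-2H-chromen-2-one (carbinol centre either configuration) | C[Si](C)(C)C#C[C@@](C)(CC/C(C)=C\[Si](C)(C)C)C(O)c1c(OC)cc(OC)c2ccc(=O)oc12
A6 | alternative 3 | (1S,6S)-6-[2,4-dimethoxy-6-(methoxymethoxy)phenyl]-1,4-dimethylcyclohex-3-ene-1-carboxylic acid (aryl cis to carboxyl) | OC(=O)[C@@]1(C)CCC(C)=C[C@H]1c1c(OCOC)cc(OC)cc1OC
A7 | alternative 3 | (6R)-6-{(E)-2-[2,4-dimethoxy-6-(methoxymethoxy)phenyl]ethenyl}-3,6-dimethyloxan-2-one (C3 either configuration) | O=C1O[C@@](C)(/C=C/c2c(OCOC)cc(OC)cc2OC)CCC1C
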